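**Retrosynthetic overview**

1. Molephantinin is reached by removing a 4-methoxybenzyl (PMB) ether from O5 of the otherwise complete macrolide.
2. Key disconnection: C6–C7 and C11–C12 (and with them the lactone O–C12 bond) are made in one flask from an acyclic allenyl keto-aldehyde and methyl chloroformate. The ten-membered carbocycle closes first and the γ-lactone closes onto it.
3. Enabling feature: the C13=C11–C7 unit of the α-methylene-γ-butyrolactone ring is a masked terminal allene (C7=C11=C13) next to the C8 ester. Its central carbon C11 can take the one-carbon unit C12, and its inner terminus C7 then becomes an allyl nucleophile for a C6 aldehyde. The (1(10)E,3Z)-dienone arm C10–C4 is already in place and turns the chain back on itself.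
4. The keto-aldehyde comes from a C2–C3 Nozaki–Hiyama–Kishi union of a (Z)-iodoalkene (C3–C6, C15; C5 from (R)-glyceraldehyde acetonide) with an (E)-enal (C7–C10, C1, C2, C11, C13, C14, tiglate), followed by a double oxidation.
5. The enal comes from 3-(trimethylsilyl)propynal by asymmetric propargylation (C8), methylalumination/formaldehyde (C1=C10, C2), alkyne-to-allene homologation (C13) and tigloylation.

Key step: step 14

Remark: locants C1–C15 follow germacranolide numbering (ring C1–C10; lactone O–C6, C7, C11(=C13), C12; ester on C8; hydroxyl on C5).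
Remark: (S)-TRIP is assumed to give the S carbinol in step 6 by analogy with aryl aldehydes; if a Mosher ester of the first batch shows the opposite sense, the antipodal catalyst is used.

**Route**

Step 1
Reactants: 1 (R)-2,2-dimethyl-1,3-dioxolane-4-carbaldehyde
Product: 2 (4S)-4-ethynyl-2,2-dimethyl-1,3-dioxolane
Conditions: Ohira–Bestmann reagent, K2CO3, MeOH, 0 °C to rt
Reagents that add atoms: dimethyl (1-diazo-2-oxopropyl)phosphonate, CC(=O)C(=[N+]=[N-])P(=O)(OC)OC
Why: Seyferth–Gilbert homologation with the Ohira–Bestmann reagent turns the aldehyde into the terminal alkyne under conditions known not to epimerise this α-alkoxy aldehyde, so the C5 centre of the target is taken unchanged from the chiral pool.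

Step 2
Reactants: 2 (4S)-4-ethynyl-2,2-dimethyl-1,3-dioxolane
Product: 3 (2S)-but-3-yne-1,2-diol
Conditions: Dowex 50WX8 (H+ form), MeOH, rt
Reagents that add atoms: none
Why: Acid-catalysed transacetalisation to methanol frees the diol without touching the alkyne or the stereocentre.

Step 3
Reactants: 3 (2S)-but-3-yne-1,2-diol
Product: 4 (2S,3Z)-4-iodo-3-methylbut-3-ene-1,2-diol
Conditions: MeMgBr (4 equiv), CuI (20 mol %), THF, −10 °C to rt; then I2, −60 to 0 °C
Reagents that add atoms: methylmagnesium bromide, C[Mg]Br; iodine, II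
Why: Copper-catalysed carbomagnesiation of the propargylic alkoxide puts methyl on the inner alkyne carbon and magnesium anti to it at the terminus (five-membered alkoxide chelate), and iodinolysis with retention gives the (Z)-iodoalkene that fixes the C3=C4 geometry of the target.

Step 4
Reactants: 4 (2S,3Z)-4-iodo-3-methylbut-3-ene-1,2-diol
Product: 5 (4S)-4-[(1Z)-1-iodoprop-1-en-2-yl]-2-(4-methoxyphenyl)-1,3-dioxolane (both epimers at the acetal carbon)
Conditions: 4-MeOC6H4CH(OMe)2, PPTS (cat.), CH2Cl2, rt
Reagents that add atoms: 4-methoxybenzaldehyde dimethyl acetal, COC(OC)c1ccc(OC)cc1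
Why: Acid-catalysed acetal exchange forms the five-membered 4-methoxybenzylidene acetal of the 1,2-diol, whose new acetal centre is a mixture that is destroyed in the next step.

Step 5
Reactants: 5 (4S)-4-[(1Z)-1-iodoprop-1-en-2-yl]-2-(4-methoxyphenyl)-1,3-dioxolane
Product: 6 (2S,3Z)-4-iodo-2-[(4-methoxyphenyl)methoxy]-3-methylbut-3-en-1-ol
Conditions: i-Bu2AlH (3 equiv), CH2Cl2, −78 to 0 °C
Reagents that add atoms: none
Why: Regioselective reductive opening of the arylidene acetal, in which aluminium binds the less hindered primary oxygen and hydride opens the acetal so that the PMB ether stays on the secondary allylic oxygen and the primary alcohol is freed.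

Step 6
Reactants: 7 3-(trimethylsilyl)prop-2-ynal; 8 allenylboronic acid pinacol ester (4,4,5,5-tetramethyl-2-(propa-1,2-dien-1-yl)-1,3,2-dioxaborolane)
Product: 9 (3S)-1-(trimethylsilyl)hexa-1,5-diyn-3-ol
Conditions: (S)-TRIP (3,3′-bis(2,4,6-triisopropylphenyl)-1,1′-binaphthyl-2,2′-diyl hydrogen phosphate, 5 mol %), 4 Å MS, toluene, 0 °C
Reagents that add atoms: none
Why: Chiral phosphoric acid-catalysed propargylation, in which the allenylboronate reacts through a closed six-membered SE2′ transition state on the catalyst-bound aldehyde, so that only the homopropargylic alcohol forms and the catalyst sets the new C8 carbinol centre as S.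

Step 7
Reactants: 9 (3S)-1-(trimethylsilyl)hexa-1,5-diyn-3-ol
Product: 10 (2E,5S)-3-methyl-7-(trimethylsilyl)hept-2-en-6-yne-1,5-diol
Conditions: Me3Al (4.5 equiv), Cp2ZrCl2 (20 mol %), H2O (1.5 equiv), CH2Cl2, −20 °C; then n-BuLi, (CH2O)n, THF, −20 °C to rt
Reagents that add atoms: trimethylaluminium, C[Al](C)C; paraformaldehyde (as formaldehyde), C=O
Why: Zirconium-catalysed methylalumination (Negishi carboalumination) adds methyl and aluminium syn across the terminal alkyne with methyl on the inner carbon, the silylated alkyne reacting far more slowly, and the alkenylalanate is trapped by formaldehyde with retention to give the (E)-3-methylallylic alcohol that fixes the C1=C10 geometry.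

Step 8
Reactants: 10 (2E,5S)-3-methyl-7-(trimethylsilyl)hept-2-en-6-yne-1,5-diol
Product: 11 (2E,5S)-3-methylhept-2-en-6-yne-1,5-diol
Conditions: K2CO3 (cat.), MeOH, rt
Reagents that add atoms: none
Why: Base-catalysed methanolysis of the alkynyl C–Si bond (protodesilylation) frees the terminal alkyne and leaves both alcohols and the stereocentre untouched.

Step 9
Reactants: 11 (2E,5S)-3-methylhept-2-en-6-yne-1,5-diol
Product: 12 (2E,5S)-3-methylocta-2,6,7-triene-1,5-diol
Conditions: (CH2O)n (2.5 equiv), CuI (0.5 equiv), Cy2NH (1.8 equiv), 1,4-dioxane, reflux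
Reagents that add atoms: paraformaldehyde (as formaldehyde), C=O
Why: Crabbé homologation, in which Mannich condensation of the terminal alkyne with formaldehyde and the amine followed by copper-mediated 1,5-hydride transfer converts C≡CH into CH=C=CH2, tolerates free hydroxyl groups and does not touch the carbinol centre.

Step 10
Reactants: 12 (2E,5S)-3-methylocta-2,6,7-triene-1,5-diol
Product: 13 (2E,5S)-5-hydroxy-3-methylocta-2,6,7-trienal
Conditions: TEMPO (10 mol %), PhI(OAc)2 (1.1 equiv), CH2Cl2, rt
Reagents that add atoms: none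
Why: Oxoammonium (TEMPO) oxidation is selective for the primary allylic alcohol over the secondary allenic alcohol and should stop at the (E)-enal.

Step 11
Reactants: 13 (2E,5S)-5-hydroxy-3-methylocta-2,6,7-trienal
Product: 14 (4S,6E)-6-methyl-8-oxoocta-1,2,6-trien-4-yl (2E)-2-methylbut-2-enoate
Conditions: tigloyl chloride (1.5 equiv), pyridine, DMAP (cat.), CH2Cl2, 0 °C
Reagents that add atoms: (E)-2-methylbut-2-enoyl chloride (tigloyl chloride), C/C=C(\C)C(Cl)=O
Why: DMAP-catalysed acylation of the secondary alcohol by the acid chloride installs the tiglate with retention at C8, and pyridine at 0 °C is mild enough to avoid vinylogous β-elimination of the new ester.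

Step 12
Reactants: 6 (2S,3Z)-4-iodo-2-[(4-methoxyphenyl)methoxy]-3-methylbut-3-en-1-ol; 14 (4S,6E)-6-methyl-8-oxoocta-1,2,6-trien-4-yl (2E)-2-methylbut-2-enoate
Product: 15 (4S,6E,9Z,11S)-8,12-dihydroxy-11-[(4-methoxyphenyl)methoxy]-6,10-dimethyldodeca-1,2,6,9-tetraen-4-yl (2E)-2-methylbut-2-enoate (both C8 epimers)
Conditions: CrCl2 (6 equiv), NiCl2 (2 mol %), DMSO, rt
Reagents that add atoms: none
Why: Nozaki–Hiyama–Kishi coupling, in which the alkenyl iodide passes via nickel to chromium with retention of the Z geometry and adds 1,2 to the enal in the presence of the ester, the allene and the free hydroxyl, the new carbinol centre being formed unselectively and removed in step 13.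

Step 13
Reactants: 15 (4S,6E,9Z,11S)-8,12-dihydroxy-11-[(4-methoxyphenyl)methoxy]-6,10-dimethyldodeca-1,2,6,9-tetraen-4-yl (2E)-2-methylbut-2-enoate
Product: 16 (4S,6E,9Z,11S)-11-[(4-methoxyphenyl)methoxy]-6,10-dimethyl-8,12-dioxododeca-1,2,6,9-tetraen-4-yl (2E)-2-methylbut-2-enoate
Conditions: Dess–Martin periodinane (3 equiv), NaHCO3, CH2Cl2, 0 °C to rt; used crude
Reagents that add atoms: none
Why: Dess–Martin oxidation converts the bis-allylic alcohol into the cross-conjugated dienone and the primary alcohol into the α-alkoxy aldehyde in one buffered, non-basic operation that should spare the C5 centre and the Z-enone.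

Step 14
Reactants: 16 (4S,6E,9Z,11S)-11-[(4-methoxyphenyl)methoxy]-6,10-dimethyl-8,12-dioxododeca-1,2,6,9-tetraen-4-yl (2E)-2-methylbut-2-enoate
Product: 19 (3aR,4S,6E,9Z,11S,11aS)-11-[(4-methoxyphenyl)methoxy]-6,10-dimethyl-3-methylidene-2,8-dioxo-2,3,3a,4,5,8,11,11a-octahydrocyclodeca[b]furan-4-yl (2E)-2-methylbut-2-enoate, via allylchromium reagent 17 (not isolated), via ten-membered hydroxy ester 18 (not isolated)
Conditions: ClCO2Me (3 equiv), NiCl2(dme) (10 mol %), 4,4′-di-tert-butyl-2,2′-bipyridine (12 mol %), CrCl2 (6 equiv), THF–MeCN 3:1, 25 °C, 16 added by syringe pump over 12 h (final 2 mM); aq. NH4Cl work-up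
Reagents that add atoms: methyl chloroformate, COC(Cl)=O
Why: Proposed new method: zerovalent nickel, formed from NiCl2(dme) and CrCl2, should add oxidatively to methyl chloroformate, and the methoxycarbonylnickel chloride should insert the terminal C11=C13 bond of the allene with the ester carbon going to the central carbon (first new bond, C11–C12), giving a 2-(methoxycarbonyl)-π-allylnickel that CrCl2 converts into the trivalent allylchromium 17; 17 adds through its substituted terminus C7 to the C6 aldehyde (second new bond, C6–C7) and the chromium alkoxide of 18 then expels methoxide from the neighbouring ester. The closest known reaction types are chromium-mediated three-component couplings in which an organometal made from an organic halide adds to an allene or 1,3-diene and the resulting allylchromium adds to an aldehyde, nickel-catalysed reductive alkoxycarbonylation with chloroformates, and the CrCl2-mediated macrocyclic Barbier allylation of C6 aldehydes by 2-(alkoxycarbonyl)allyl halides that closes germacranolide rings. The ten-membered carbocycle closes by intramolecular carbonyl allylation through a six-membered chair at chromium, and the γ-lactone closes by 5-exo-trig acyl substitution of the C6 alkoxide on the C12 ester. C7 relative to C6 is controlled by the Zimmerman–Traxler chair with the C8 branch equatorial (anti adduct, hence the 6,7-trans lactone); the absolute sense of the pair is expected to be controlled by the resident C5 and C8 centres, with chromium bridging the aldehyde oxygen and the C5 ether oxygen and both ring arms extended, and this facial control is the least certain element. The step needs aldehyde-over-ketone selectivity (organochromium reagents discriminate strongly, and attack of C7 on C2 would need a trans-cyclohexene because C1=C10 is E), attack through C7 and not C13 (normal γ-selectivity of allylchromium; C13 attack would give a twelve-membered ring), and cyclisation over oligomerisation (slow addition at 2 mM). The allene is the only π-system expected to insert, because all other alkenes are trisubstituted and conjugated.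

Step 15
Reactants: 19 (3aR,4S,6E,9Z,11S,11aS)-11-[(4-methoxyphenyl)methoxy]-6,10-dimethyl-3-methylidene-2,8-dioxo-2,3,3a,4,5,8,11,11a-octahydrocyclodeca[b]furan-4-yl (2E)-2-methylbut-2-enoate
Product: 20 molephantinin, (3aR,4S,6E,9Z,11S,11aS)-11-hydroxy-6,10-dimethyl-3-methylidene-2,8-dioxo-2,3,3a,4,5,8,11,11a-octahydrocyclodeca[b]furan-4-yl (2E)-2-methylbut-2-enoate
Conditions: DDQ (1.5 equiv), CH2Cl2–pH 7 phosphate buffer 10:1, 0 °C to rt
Reagents that add atoms: none
Why: Oxidative cleavage of the PMB ether by DDQ (hydride abstraction, then hydrolysis of the oxocarbenium ion) frees the C5 hydroxyl under neutral conditions that should leave the dienone, the tiglate and the α-methylene lactone intact.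

**Compound list**

1 | (R)-2,2-dimethyl-1,3-dioxolane-4-carbaldehyde | O=C[C@H]1COC(C)(C)O1 | starting material
2 | (4S)-4-ethynyl-2,2-dimethyl-1,3-dioxolane | C#C[C@H]1COC(C)(C)O1 | intermediate
3 | (2S)-but-3-yne-1,2-diol | C#C[C@H](O)CO | intermediate
4 | (2S,3Z)-4-iodo-3-methylbut-3-ene-1,2-diol | I/C=C(/C)[C@@H](CO)O | intermediate
5 | (4S)-4-[(1Z)-1-iodoprop-1-en-2-yl]-2-(4-methoxyphenyl)-1,3-dioxolane (acetal epimers) | I/C=C(/C)[C@H]1COC(c2ccc(OC)cc2)O1 | intermediate
6 | (2S,3Z)-4-iodo-2-[(4-methoxyphenyl)methoxy]-3-methylbut-3-en-1-ol | I/C=C(/C)[C@@H](CO)OCc1ccc(OC)cc1 | intermediate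
7 | 3-(trimethylsilyl)prop-2-ynal | C[Si](C)(C)C#CC=O | starting material
8 | allenylboronic acid pinacol ester | C=C=CB1OC(C)(C)C(C)(C)O1 | starting material
9 | (3S)-1-(trimethylsilyl)hexa-1,5-diyn-3-ol | C[Si](C)(C)C#C[C@@H](O)CC#C | intermediate
10 | (2E,5S)-3-methyl-7-(trimethylsilyl)hept-2-en-6-yne-1,5-diol | C[Si](C)(C)C#C[C@@H](O)C/C(C)=C/CO | intermediate
11 | (2E,5S)-3-methylhept-2-en-6-yne-1,5-diol | C#C[C@@H](O)C/C(C)=C/CO | intermediate
12 | (2E,5S)-3-methylocta-2,6,7-triene-1,5-diol | C=C=C[C@@H](O)C/C(C)=C/CO | intermediate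
13 | (2E,5S)-5-hydroxy-3-methylocta-2,6,7-trienal | C=C=C[C@@H](O)C/C(C)=C/C=O | intermediate
14 | (4S,6E)-6-methyl-8-oxoocta-1,2,6-trien-4-yl (2E)-2-methylbut-2-enoate | C=C=C[C@@H](OC(=O)/C(C)=C/C)C/C(C)=C/C=O | intermediate
15 | (4S,6E,9Z,11S)-8,12-dihydroxy-11-[(4-methoxyphenyl)methoxy]-6,10-dimethyldodeca-1,2,6,9-tetraen-4-yl (2E)-2-methylbut-2-enoate (C8 epimers) | C=C=C[C@@H](OC(=O)/C(C)=C/C)C/C(C)=C/C(O)/C=C(/C)[C@@H](CO)OCc1ccc(OC)cc1 | intermediate
16 | (4S,6E,9Z,11S)-11-[(4-methoxyphenyl)methoxy]-6,10-dimethyl-8,12-dioxododeca-1,2,6,9-tetraen-4-yl (2E)-2-methylbut-2-enoate | C=C=C[C@@H](OC(=O)/C(C)=C/C)C/C(C)=C/C(=O)/C=C(/C)[C@@H](C=O)OCc1ccc(OC)cc1 | intermediate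
17 | 2-(methoxycarbonyl)allylchromium dichloride derived from 16 (σ-allyl form, C8 trans to CH2Cr, solvent ligands omitted) | COC(=O)/C(C[Cr](Cl)Cl)=C\[C@@H](OC(=O)/C(C)=C/C)C/C(C)=C/C(=O)/C=C(/C)[C@@H](C=O)OCc1ccc(OC)cc1 | intermediate (not isolated)
18 | methyl (1(10)E,3Z,5S,6S,7S,8S)-6-hydroxy-5-[(4-methoxyphenyl)methoxy]-8-[(2E)-2-methylbut-2-enoyloxy]-2-oxogermacra-1(10),3,11(13)-trien-12-oate (present as its chromium alkoxide) | C=C(C(=O)OC)[C@@H]1[C@@H](OC(=O)/C(C)=C/C)C/C(C)=C/C(=O)/C=C(/C)[C@H](OCc2ccc(OC)cc2)[C@H]1O | intermediate (not isolated)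
19 | (3aR,4S,6E,9Z,11S,11aS)-11-[(4-methoxyphenyl)methoxy]-6,10-dimethyl-3-methylidene-2,8-dioxo-2,3,3a,4,5,8,11,11a-octahydrocyclodeca[b]furan-4-yl (2E)-2-methylbut-2-enoate | C=C1C(=O)O[C@H]2[C@H]1[C@@H](OC(=O)/C(C)=C/C)C/C(C)=C/C(=O)/C=C(/C)[C@@H]2OCc3ccc(OC)cc3 | intermediate
20 | molephantinin | C=C1C(=O)O[C@H]2[C@H]1[C@@H](OC(=O)/C(C)=C/C)C/C(C)=C/C(=O)/C=C(/C)[C@@H]2O | target

**Step count and risks**

Total step count: 15. Longest linear sequence: 10 steps (steps 6–15, from 7 to 20); steps 1–5 form the second branch, which joins at step 12.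

Steps most likely to fail:

1. Step 14 (proposed new method). Insertion of the allene into the methoxycarbonyl–nickel bond may be outrun by decarbonylation or direct reduction of the chloroformate. Ring closure may lose to oligomerisation or to attack through the unsubstituted allyl terminus. Facial selectivity with respect to C5 and C8 may be poor. The fallback separates the event into three known reactions and sets out from 16. Bromine (1.0 equiv, CH2Cl2, −78 °C) adds to the allene, the only electron-rich C=C bond, to give the 2-bromoallyl bromide F1 (its allylic isomer behaves the same). CrCl2 alone (THF–DMF, high dilution, no nickel, so the vinylic C–Br bond survives) then effects the known macrocyclic Barbier allylation of the aldehyde to give the ten-membered 2-bromoallylic alcohol F2. Pd(PPh3)4 (cat.), CO (1 atm), Et3N, MeCN, 60 °C closes the lactone by the known carbonylative lactonisation of 2-bromo homoallylic alcohols. The fallback comes back to the route at 19.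

2. Step 12. The allene may insert into the alkenylnickel intermediate before transfer to chromium, or the hindered Z-alkenyl species may couple slowly and isomerise. The fallback replaces nickel/chromium catalysis by halogen–lithium exchange and sets out from 6. Silylation (Et3SiCl, imidazole, CH2Cl2) gives the triethylsilyl ether F3. t-BuLi (2.1 equiv, Et2O, −78 °C) generates the alkenyllithium with retention, and this adds 1,2 to 14 at −78 °C, where the aldehyde reacts well before the ester, to give the silyl-protected adduct F4. HF·pyridine in THF removes the silyl group, and the fallback comes back to the route at 15.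

3. Step 13. Enolisation of the α-alkoxy aldehyde, whose C5–H is also the γ-position of the new enone, may erode the C5 configuration or move the C3=C4 bond while both oxidations run together. The fallback oxidises in two chemoselective stages and sets out from 15. MnO2 (CH2Cl2, rt) oxidises only the bis-allylic alcohol and gives the stable hydroxy dienone F5. The primary alcohol is then oxidised by TEMPO/PhI(OAc)2 (CH2Cl2, 0 °C) immediately before step 14, so the aldehyde is never stored, and the fallback comes back to the route at 16.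

Further compounds
F1 | step 14 | (4S,6E,9Z,11S)-1,2-dibromo-11-[(4-methoxyphenyl)methoxy]-6,10-dimethyl-8,12-dioxododeca-2,6,9-trien-4-yl (2E)-2-methylbut-2-enoate (C2=C3 geometry not defined) | BrCC(Br)=C[C@@H](OC(=O)/C(C)=C/C)C/C(C)=C/C(=O)/C=C(/C)[C@@H](C=O)OCc1ccc(OC)cc1
F2 | step 14 | (1(10)E,3Z)-11-bromo-6-hydroxy-5-[(4-methoxyphenyl)methoxy]-2-oxo-12-norgermacra-1(10),3,11(13)-trien-8-yl (2E)-2-methylbut-2-enoate, C5 to C8 arranged as in 18 | C=C(Br)[C@@H]1[C@@H](OC(=O)/C(C)=C/C)C/C(C)=C/C(=O)/C=C(/C)[C@H](OCc2ccc(OC)cc2)[C@H]1O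
F3 | step 12 | triethyl{[(2S,3Z)-4-iodo-2-[(4-methoxyphenyl)methoxy]-3-methylbut-3-en-1-yl]oxy}silane | I/C=C(/C)[C@@H](CO[Si](CC)(CC)CC)OCc1ccc(OC)cc1
F4 | step 12 | (4S,6E,9Z,11S)-8-hydroxy-11-[(4-methoxyphenyl)methoxy]-6,10-dimethyl-12-[(triethylsilyl)oxy]dodeca-1,2,6,9-tetraen-4-yl (2E)-2-methylbut-2-enoate (C8 epimers) | C=C=C[C@@H](OC(=O)/C(C)=C/C)C/C(C)=C/C(O)/C=C(/C)[C@@H](CO[Si](CC)(CC)CC)OCc1ccc(OC)cc1
F5 | step 13 | (4S,6E,9Z,11S)-12-hydroxy-11-[(4-methoxyphenyl)methoxy]-6,10-dimethyl-8-oxododeca-1,2,6,9-tetraen-4-yl (2E)-2-methylbut-2-enoate | C=C=C[C@@H](OC(=O)/C(C)=C/C)C/C(C)=C/C(=O)/C=C(/C)[C@@H](CO)OCc1ccc(OC)cc1
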